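The runs are calculated with constants of no real substance; the scatter is artificial.

In the first minutes of both earlier runs the product rose and then stood, on average at 0.0702 M in ochre and 0.121 M in grey, with reagent left over, so I wrote the balance of the reagent, the limiting reagent in your flask: reagent left is charge minus product, with what the catalyst can hold neglected. I supposed that free catalyst is lost in step with the product standing and turns over in step with the reagent left. Summed to the stop, ochre then gave 0.0589 M and grey 0.0589 M of what I called the catalyst budget, the reagent charge times ln(charge over reagent left), minus the product.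

in all of them: starting material 0.20 M; free catalyst 0.40 mM
- ochre: reagent 0.094 M; run made earlier
- grey: reagent 0.21 M; run made earlier
- flask: reagent 0.140 M; time 80 min

| run | time / min | starting material / % | product / % |
|---|---|---|---|
| ochre | 5.00 | 66.7 | 34.2 |
| ochre | 8.00 | 66.5 | 33.9 |
| ochre | 12.0 | 65.0 | 35.1 |
| ochre | 20.0 | 65.5 | 35.4 |
| ochre | 30.0 | 65.2 | 34.5 |
| ochre | 40.0 | 65.6 | 35.3 |
| ochre | 60.0 | 65.1 | 35.2 |
| grey | 3.00 | 44.6 | 55.1 |
| grey | 10.0 | 40.0 | 60.5 |
| grey | 20.0 | 39.8 | 59.8 |
| grey | 30.0 | 39.5 | 60.3 |
| grey | 40.0 | 40.3 | 60.0 |
| grey | 50.0 | 38.8 | 60.7 |
| grey | 60.0 | 38.5 | 61.0 |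

(standard deviation of a reading: 0.5 percentage points)

- part of the starting material gone at 80 min
- the product standing at 80 min, as a percentage of the starting material charged

I held that budget for your flask, which has the same charges of free catalyst and starting material. From the straight line between the plateaus, 0.0902 M, one Newton step gave 0.0926 M, which is 46.3% of the starting material. Your forecast stood at 47% gone and 47% product, with “No simple model fits exactly.” Mine came out a little lower, by a different route.

The flask gave 46.5% gone and 46.1% product.

    starting material + free catalyst ⇌ catalyst intermediate A (K = 140 /M, k = 130 /M/s)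
    reagent + catalyst intermediate A ⇌ catalyst intermediate B (K = 2.40 /M, k = 29.0 /M/s)
    catalyst intermediate B → catalyst intermediate C (k = 75.0 /s)
    catalyst intermediate C → free catalyst + product (k = 22.0 /s)
    catalyst intermediate A + product → spent catalyst (k = 0.170 /M/s)

Its product returns a budget of 0.0582 M, and the neighbour with 0.084 M of reagent, which gave 32.2% product, returns 0.0577 M, against the 0.0589 M read from ochre. The flask had come to rest: spent catalyst stood at 99.4% of the catalyst charged after 8.00 min and 100% after 40.0 min, with 34% of the reagent charged and 54% of the starting material charged still there at 80.0 min. Ten times the time changed nothing: at 800 min the flask still showed 46.5% gone and 46.1% product.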